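## Retrosynthetic overview

1. Numbering: CO2H = C1, lactone C=O = C24, CH2OH carbon = C25. The last C–C bond is C11–C12, by Suzuki–Miyaura coupling of a C1–C11 vinyl iodide acid with a C12–C24 (E)-alkenylboronate; C8 is carried as a carbinol and oxidised to the ketone only afterwards, then desilylation.
2. The usual C6–C7 ketone aldol is avoided (it is doubly mismatched for this anti,anti isomer). The C5–C7 triad comes from methacrolein by a MgCl2-catalysed anti-aldol (C6, C7) and a one-pot substrate-controlled 9-BBN hydroboration/B-alkyl Suzuki (sets C5, forges C3–C4 with the enoate in place).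
3. Bold step: C9 is set by an Evans syn-aldol of a 3-alkynoyl imide across C8–C9. The imide carbon becomes C25H2OH and the alkyne becomes the (10E)-vinyl iodide by hydrozirconation.
4. Right half: the same propionyl imide 1 gives C15 by propargylation; a Stork–Zhao olefination gives the (Z)-vinyl iodide (16Z); Stille coupling with a stannyl lactone gives the (16Z,18E)-diene.
5. Ring: the only ring, the dihydropyranone, is closed first, by ring-closing metathesis after anti-crotylboration and acryloylation, before any fragment coupling.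

Assumption: the stereochemistry is taken exactly as written in the SMILES (5R,6R,7R,9S,15R; lactone 2R,3S, i.e. trans), and 7 and 29 are taken as catalogue compounds. TBS = tert-butyldimethylsilyl; Ipc = isopinocampheyl. The route is a paper design, not run in the laboratory.

## Route

Step 1
Reactants: 1 (4S)-4-benzyl-3-propanoyl-1,3-oxazolidin-2-one; 2 2-methylprop-2-enal (methacrolein)
Product: 4 (4S)-4-benzyl-3-[(2R,3S)-3-hydroxy-2,4-dimethylpent-4-enoyl]-1,3-oxazolidin-2-one, via O-trimethylsilyl aldol adduct 3 (not isolated)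
Conditions: MgCl2 (20 mol%), Et3N, Me3SiCl, EtOAc, rt; then CF3CO2H, MeOH
Reagents that add atoms: none
Why: MgCl2-catalysed Evans anti-aldol, in which the chelated (Z)-magnesium enolate is attacked by the non-enolisable enal on the face opposite the benzyl group (the face used in Evans alkylations) through a boat transition state, giving the 2,3-anti adduct that fixes C7 and C6.

Step 2
Reactants: 4 anti-aldol adduct
Product: 5 (4S)-4-benzyl-3-[(2R,3S)-3-(tert-butyldimethylsilyloxy)-2,4-dimethylpent-4-enoyl]-1,3-oxazolidin-2-one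
Conditions: TBSOTf, 2,6-lutidine, CH2Cl2, −78 to 0 °C
Reagents that add atoms: tert-butyldimethylsilyl trifluoromethanesulfonate, CC(C)(C)[Si](C)(C)OS(=O)(=O)C(F)(F)F
Why: Silyl ether protection of the hindered secondary alcohol with the silyl triflate; no stereocentre is touched.

Step 3
Reactants: 5 silyl ether imide
Product: 6 (2S,3S)-3-(tert-butyldimethylsilyloxy)-2,4-dimethylpent-4-en-1-ol
Conditions: LiBH4, MeOH (1 equiv), THF, 0 °C
Reagents that add atoms: none
Why: Reductive removal of the Evans auxiliary, the hydride attacking the exocyclic imide carbonyl to give the primary alcohol (C8) without touching C6 or C7.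

Step 4
Reactants: 6 allylic silyl ether alcohol; 7 ethyl (2E)-3-iodobut-2-enoate
Product: 9 ethyl (2E,5R,6R,7S)-6-(tert-butyldimethylsilyloxy)-8-hydroxy-3,5,7-trimethyloct-2-enoate, via bis(9-BBN) adduct 8 (not isolated)
Conditions: 9-BBN (2.5 equiv), THF, 0 °C to rt; then 7, Pd(dppf)Cl2 (5 mol%), AsPh3, K3PO4 (aq.), DMF, rt
Reagents that add atoms: none
Why: Substrate-controlled hydroboration followed by B-alkyl Suzuki–Miyaura coupling, in which 9-BBN adds to the 1,1-disubstituted alkene under allylic-strain control (Still–Barrish sense) so that the new C5 methyl is anti to the C6 silyloxy group, and the primary alkylborane couples with retention of the (E)-iodoenoate geometry.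

Step 5
Reactants: 9 hydroxy ester
Product: 10 ethyl (2E,5R,6R,7R)-6-(tert-butyldimethylsilyloxy)-3,5,7-trimethyl-8-oxooct-2-enoate
Conditions: Dess–Martin periodinane, NaHCO3, CH2Cl2, 0 °C to rt
Reagents that add atoms: none
Why: Dess–Martin oxidation of the primary alcohol under buffered conditions gives the α-methyl aldehyde without epimerising C7; it is used at once.

Step 6
Reactants: 11 (4R)-4-benzyl-1,3-oxazolidin-2-one; 12 pent-3-ynoic acid
Product: 14 (4R)-4-benzyl-3-(pent-3-ynoyl)-1,3-oxazolidin-2-one, via mixed pivalic anhydride 13 (not isolated)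
Conditions: t-BuCOCl, Et3N, THF, −20 °C; then 11, LiCl, −20 °C to rt
Reagents that add atoms: none
Why: N-acylation of the oxazolidinone through the mixed pivalic anhydride (LiCl-assisted), cold enough that the 3-alkynoyl unit does not isomerise to the allene.

Step 7
Reactants: 10 C1–C8 aldehyde; 14 3-alkynoyl imide
Product: 17 ethyl (2E,5R,6R,7S,8S,9R)-9-{[(4R)-4-benzyl-2-oxo-1,3-oxazolidin-3-yl]carbonyl}-6-(tert-butyldimethylsilyloxy)-8-hydroxy-3,5,7-trimethyldodec-2-en-10-ynoate, via dibutylboron (Z)-enolate 15 (not isolated), via dibutylboron aldolate 16 (not isolated)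
Conditions: 14, Bu2BOTf, i-Pr2NEt, CH2Cl2, −78 °C; then 10, −78 to 0 °C; then pH 7 buffer, MeOH, H2O2, 0 °C
Reagents that add atoms: none
Why: Evans syn-aldol through a Zimmerman–Traxler chair, in which the (Z)-boron enolate of the (R)-imide adds on the face opposite the benzyl group and so sets C9 by auxiliary control (the syn C8 carbinol is oxidised in step 23, so its configuration is irrelevant).

Step 8
Reactants: 17 aldol adduct
Product: 18 ethyl (2E,5R,6R,7S,8R,9S)-6-(tert-butyldimethylsilyloxy)-8-hydroxy-9-(hydroxymethyl)-3,5,7-trimethyldodec-2-en-10-ynoate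
Conditions: LiBH4, MeOH (1 equiv), THF, 0 °C
Reagents that add atoms: none
Why: Reductive auxiliary cleavage turns the imide carbon into the C25 hydroxymethyl group, the activated imide being reduced faster than the hindered conjugated ester.

Step 9
Reactants: 18 diol
Product: 19 ethyl (2E,5R,6R,7S,8R,9S)-6-(tert-butyldimethylsilyloxy)-9-[(tert-butyldimethylsilyloxy)methyl]-8-hydroxy-3,5,7-trimethyldodec-2-en-10-ynoate
Conditions: TBSCl, imidazole, CH2Cl2, 0 °C
Reagents that add atoms: tert-butyldimethylsilyl chloride, CC(C)(C)[Si](C)(C)Cl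
Why: Selective silylation of the primary hydroxyl over the hindered secondary C8 carbinol, which stays free for the later oxidation.

Step 10
Reactants: 19 methyl alkyne
Product: 21 ethyl (2E,5R,6R,7S,8R,9S,10E)-6-(tert-butyldimethylsilyloxy)-9-[(tert-butyldimethylsilyloxy)methyl]-8-hydroxy-11-iodo-3,5,7-trimethyldodeca-2,10-dienoate, via alkenylzirconocene chloride 20 (not isolated)
Conditions: Cp2Zr(H)Cl (3 equiv), THF, rt to 40 °C; then I2, 0 °C
Reagents that add atoms: iodine, II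
Why: Hydrozirconation–iodination, in which Cp2Zr(H)Cl adds syn with zirconium on the less hindered methyl-bearing carbon (one equivalent is used up by the free hydroxyl) and iodinolysis with retention gives the (E)-2-iodoalkene that maps onto the 10E geometry.

Step 11
Reactants: 21 vinyl iodide ester
Product: 22 (2E,5R,6R,7S,8R,9S,10E)-6-(tert-butyldimethylsilyloxy)-9-[(tert-butyldimethylsilyloxy)methyl]-8-hydroxy-11-iodo-3,5,7-trimethyldodeca-2,10-dienoic acid
Conditions: LiOH, THF/MeOH/H2O, 45 °C; then 1 M HCl to pH 4, 0 °C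
Reagents that add atoms: water, O (delivered as hydroxide of LiOH, [Li+].[OH-])
Why: Saponification of the hindered enoate while no base-sensitive group (lactone, ketone) is present, so that the acid is carried free through the last three steps and needs no late deprotection.

Step 12
Reactants: 1 (4S)-4-benzyl-3-propanoyl-1,3-oxazolidin-2-one; 23 3-bromoprop-1-yne (propargyl bromide)
Product: 25 (4S)-4-benzyl-3-[(2R)-2-methylpent-4-ynoyl]-1,3-oxazolidin-2-one, via sodium (Z)-enolate 24 (not isolated)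
Conditions: NaN(SiMe3)2, THF, −78 °C; then 23, −78 to −40 °C
Reagents that add atoms: none
Why: Evans asymmetric alkylation, the chelated (Z)-sodium enolate being propargylated on the face opposite the benzyl group to set the (R)-methyl centre that becomes C15.

Step 13
Reactants: 25 alkylated imide
Product: 26 (2R)-2-methylpent-4-yn-1-ol
Conditions: LiBH4, MeOH (1 equiv), Et2O, 0 °C
Reagents that add atoms: none
Why: Reductive removal of the auxiliary gives the primary alcohol without touching the stereocentre.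

Step 14
Reactants: 26 alkynol
Product: 27 (2R)-2-methylpent-4-ynal
Conditions: Dess–Martin periodinane, NaHCO3, CH2Cl2, 0 °C; filtered solution used at once
Reagents that add atoms: none
Why: Buffered Dess–Martin oxidation gives the volatile, epimerisable α-methyl aldehyde, which is carried on in solution.

Step 15
Reactants: 27 alkynal
Product: 28 (4R,5Z)-6-iodo-4-methyloct-5-en-1-yne
Conditions: n-PrPPh3Br, n-BuLi, THF, rt; I2, −78 °C; NaN(SiMe3)2, −20 °C; then 27, −78 °C to rt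
Reagents that add atoms: propyltriphenylphosphonium bromide, CCC[P+](c1ccccc1)(c1ccccc1)c1ccccc1.[Br-]; iodine, II
Why: Stork–Zhao-type Wittig olefination, the non-stabilised α-iodo ylide reacting under kinetic control to give the (Z)-α-iodoalkene with iodine cis to the alkyl chain, which becomes the 16Z geometry.

Step 16
Reactants: 29 (2E)-3-(tributylstannyl)prop-2-en-1-ol
Product: 30 (2E)-3-(tributylstannyl)prop-2-enal
Conditions: MnO2, CH2Cl2, rt
Reagents that add atoms: none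
Why: Chemoselective allylic oxidation with MnO2 leaves the vinylstannane and its geometry intact.

Step 17
Reactants: 30 stannyl enal
Product: 32 (1E,3S,4S)-4-methyl-1-(tributylstannyl)hexa-1,5-dien-3-ol, via diisopinocampheylborinate ester 31 (not isolated)
Conditions: (E)-but-2-ene, KOt-Bu, n-BuLi, THF, −45 °C; (−)-Ipc2BOMe, −78 °C; BF3·OEt2; then 30, −78 °C; NaOH, H2O2, rt
Reagents that add atoms: (E)-but-2-ene, C/C=C/C, delivered as B-[(E)-but-2-enyl]diisopinocampheylborane, C/C=C/CB([C@@H]1C[C@@H]2C[C@H]([C@H]1C)C2(C)C)[C@@H]1C[C@@H]2C[C@H]([C@H]1C)C2(C)C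
Why: Brown crotylboration through a closed chair transition state, the (E)-crotyl group giving the anti adduct and the Ipc2B group derived from (+)-α-pinene directing attack to the si face of the aldehyde, which sets C20 and C21.

Step 18
Reactants: 32 anti homoallylic alcohol
Product: 33 (1E,3S,4S)-4-methyl-1-(tributylstannyl)hexa-1,5-dien-3-yl prop-2-enoate
Conditions: acryloyl chloride, i-Pr2NEt, CH2Cl2, 0 °C
Reagents that add atoms: acryloyl chloride, C=CC(=O)Cl
Why: O-acylation of the secondary alcohol with excess amine base so that no acid reaches the vinylstannane.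

Step 19
Reactants: 33 acrylate
Product: 34 (5S,6S)-5-methyl-6-[(E)-2-(tributylstannyl)ethenyl]-5,6-dihydro-2H-pyran-2-one
Conditions: second-generation Grubbs catalyst RuCl2(=CHPh)(PCy3)(H2IMes) (5 mol%), CH2Cl2 (5 mM), 40 °C
Reagents that add atoms: none
Why: Ring-closing metathesis of the acrylate with the terminal vinyl group closes the six-membered unsaturated lactone (the only ring), the hindered internal stannyl alkene staying a bystander and the anti relationship becoming the trans-5,6 substitution.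

Step 20
Reactants: 28 (Z)-vinyl iodide; 34 stannyl lactone
Product: 35 (5S,6R)-6-[(1E,3Z,5R)-3-ethyl-5-methylocta-1,3-dien-7-yn-1-yl]-5-methyl-5,6-dihydro-2H-pyran-2-one
Conditions: Pd2(dba)3 (5 mol%), AsPh3, NMP, rt to 40 °C
Reagents that add atoms: none
Why: Stille coupling with retention of both alkene geometries gives the (16Z,18E)-diene, and the copper-free, base-free conditions spare the terminal alkyne and the lactone.

Step 21
Reactants: 35 lactone alkyne
Product: 36 (5S,6R)-6-[(1E,3Z,5R,7E)-3-ethyl-5-methyl-8-(4,4,5,5-tetramethyl-1,3,2-dioxaborolan-2-yl)octa-1,3,7-trien-1-yl]-5-methyl-5,6-dihydro-2H-pyran-2-one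
Conditions: pinacolborane, Cy2BH (10 mol%), THF, rt
Reagents that add atoms: pinacolborane, [H]B1OC(C)(C)C(C)(C)O1
Why: Dialkylborane-catalysed hydroboration of the terminal alkyne, a syn anti-Markovnikov addition that gives the (E)-alkenylboronate while the diene, enoate and lactone are left alone at room temperature.

Step 22
Reactants: 22 vinyl iodide acid; 36 alkenylboronate lactone
Product: 37 (2E,5R,6R,7S,8R,9S,10E,12E,15R,16Z,18E)-6-(tert-butyldimethylsilyloxy)-9-[(tert-butyldimethylsilyloxy)methyl]-17-ethyl-8-hydroxy-3,5,7,11,15-pentamethyl-19-[(2R,3S)-3-methyl-6-oxo-3,6-dihydro-2H-pyran-2-yl]nonadeca-2,10,12,16,18-pentaenoic acid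
Conditions: Pd(PPh3)4 (10 mol%), TlOEt (4 equiv), THF/H2O 3:1, rt, 30 min; pH 4 work-up
Reagents that add atoms: none
Why: Suzuki–Miyaura coupling accelerated by the thallium base joins the two halves with retention of both alkene geometries to give the (10E,12E)-diene, the carboxylate and the free C8 carbinol being tolerated and the short reaction time sparing the lactone.

Step 23
Reactants: 37 C8 carbinol
Product: 38 (2E,5R,6R,7R,9S,10E,12E,15R,16Z,18E)-6-(tert-butyldimethylsilyloxy)-9-[(tert-butyldimethylsilyloxy)methyl]-17-ethyl-3,5,7,11,15-pentamethyl-19-[(2R,3S)-3-methyl-6-oxo-3,6-dihydro-2H-pyran-2-yl]-8-oxononadeca-2,10,12,16,18-pentaenoic acid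
Conditions: Dess–Martin periodinane, NaHCO3, CH2Cl2, 0 °C to rt
Reagents that add atoms: none
Why: Dess–Martin oxidation of the only free alcohol under buffered, non-epimerising conditions unveils the β,γ-unsaturated ketone at the last possible stage.

Step 24
Reactants: 38 bis-silyl ether
Product: 39 (2E,5R,6R,7R,9S,10E,12E,15R,16Z,18E)-17-ethyl-6-hydroxy-9-(hydroxymethyl)-3,5,7,11,15-pentamethyl-19-[(2R,3S)-3-methyl-6-oxo-3,6-dihydro-2H-pyran-2-yl]-8-oxononadeca-2,10,12,16,18-pentaenoic acid (target)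
Conditions: HF·pyridine, pyridine, THF, 0 °C to rt
Reagents that add atoms: none
Why: Buffered fluoride desilylation removes both silyl ethers without retro-aldol, dehydration or C9 epimerisation and leaves the acid and lactone intact.

## Compound list

1 | (4S)-4-benzyl-3-propanoyl-1,3-oxazolidin-2-one | O=C1OC[C@H](Cc2ccccc2)N1C(=O)CC | starting material
2 | 2-methylprop-2-enal (methacrolein) | C=C(C)C=O | starting material
3 | (4S)-4-benzyl-3-[(2R,3S)-2,4-dimethyl-3-(trimethylsilyloxy)pent-4-enoyl]-1,3-oxazolidin-2-one | O=C1OC[C@H](Cc2ccccc2)N1C(=O)[C@H](C)[C@H](O[Si](C)(C)C)C(C)=C | intermediate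
4 | (4S)-4-benzyl-3-[(2R,3S)-3-hydroxy-2,4-dimethylpent-4-enoyl]-1,3-oxazolidin-2-one | O=C1OC[C@H](Cc2ccccc2)N1C(=O)[C@H](C)[C@H](O)C(C)=C | intermediate
5 | (4S)-4-benzyl-3-[(2R,3S)-3-(tert-butyldimethylsilyloxy)-2,4-dimethylpent-4-enoyl]-1,3-oxazolidin-2-one | O=C1OC[C@H](Cc2ccccc2)N1C(=O)[C@H](C)[C@H](O[Si](C)(C)C(C)(C)C)C(C)=C | intermediate
6 | (2S,3S)-3-(tert-butyldimethylsilyloxy)-2,4-dimethylpent-4-en-1-ol | OC[C@H](C)[C@H](O[Si](C)(C)C(C)(C)C)C(C)=C | intermediate
7 | ethyl (2E)-3-iodobut-2-enoate | I/C(C)=C/C(=O)OCC | starting material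
8 | 9-[(2R,3R,4S)-5-(9-borabicyclo[3.3.1]nonan-9-yloxy)-3-(tert-butyldimethylsilyloxy)-2,4-dimethylpentyl]-9-borabicyclo[3.3.1]nonane | C1CCC2CCCC1B2OC[C@H](C)[C@H](O[Si](C)(C)C(C)(C)C)[C@H](C)CB1C2CCCC1CCC2 | intermediate
9 | ethyl (2E,5R,6R,7S)-6-(tert-butyldimethylsilyloxy)-8-hydroxy-3,5,7-trimethyloct-2-enoate | OC[C@H](C)[C@H](O[Si](C)(C)C(C)(C)C)[C@H](C)C/C(C)=C/C(=O)OCC | intermediate
10 | ethyl (2E,5R,6R,7R)-6-(tert-butyldimethylsilyloxy)-3,5,7-trimethyl-8-oxooct-2-enoate | O=C[C@H](C)[C@H](O[Si](C)(C)C(C)(C)C)[C@H](C)C/C(C)=C/C(=O)OCC | intermediate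
11 | (4R)-4-benzyl-1,3-oxazolidin-2-one | O=C1OC[C@@H](Cc2ccccc2)N1 | starting material
12 | pent-3-ynoic acid | CC#CCC(=O)O | starting material
13 | 2,2-dimethylpropanoic pent-3-ynoic anhydride | CC#CCC(=O)OC(=O)C(C)(C)C | intermediate
14 | (4R)-4-benzyl-3-(pent-3-ynoyl)-1,3-oxazolidin-2-one | O=C1OC[C@@H](Cc2ccccc2)N1C(=O)CC#CC | intermediate
15 | (4R)-4-benzyl-3-[(1Z)-1-(dibutylboranyloxy)pent-1-en-3-yn-1-yl]-1,3-oxazolidin-2-one | CCCCB(CCCC)O/C(=C\C#CC)N1[C@H](Cc2ccccc2)COC1=O | intermediate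
16 | ethyl (2E,5R,6R,7S,8S,9R)-9-{[(4R)-4-benzyl-2-oxo-1,3-oxazolidin-3-yl]carbonyl}-6-(tert-butyldimethylsilyloxy)-8-(dibutylboranyloxy)-3,5,7-trimethyldodec-2-en-10-ynoate | O=C1OC[C@@H](Cc2ccccc2)N1C(=O)[C@H](C#CC)[C@@H](OB(CCCC)CCCC)[C@H](C)[C@H](O[Si](C)(C)C(C)(C)C)[C@H](C)C/C(C)=C/C(=O)OCC | intermediate
17 | ethyl (2E,5R,6R,7S,8S,9R)-9-{[(4R)-4-benzyl-2-oxo-1,3-oxazolidin-3-yl]carbonyl}-6-(tert-butyldimethylsilyloxy)-8-hydroxy-3,5,7-trimethyldodec-2-en-10-ynoate | O=C1OC[C@@H](Cc2ccccc2)N1C(=O)[C@H](C#CC)[C@@H](O)[C@H](C)[C@H](O[Si](C)(C)C(C)(C)C)[C@H](C)C/C(C)=C/C(=O)OCC | intermediate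
18 | ethyl (2E,5R,6R,7S,8R,9S)-6-(tert-butyldimethylsilyloxy)-8-hydroxy-9-(hydroxymethyl)-3,5,7-trimethyldodec-2-en-10-ynoate | OC[C@H](C#CC)[C@@H](O)[C@H](C)[C@H](O[Si](C)(C)C(C)(C)C)[C@H](C)C/C(C)=C/C(=O)OCC | intermediate
19 | ethyl (2E,5R,6R,7S,8R,9S)-6-(tert-butyldimethylsilyloxy)-9-[(tert-butyldimethylsilyloxy)methyl]-8-hydroxy-3,5,7-trimethyldodec-2-en-10-ynoate | CC(C)(C)[Si](C)(C)OC[C@H](C#CC)[C@@H](O)[C@H](C)[C@H](O[Si](C)(C)C(C)(C)C)[C@H](C)C/C(C)=C/C(=O)OCC | intermediate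
20 | ethyl (2E,5R,6R,7R,8R,9S,10E)-6-(tert-butyldimethylsilyloxy)-9-[(tert-butyldimethylsilyloxy)methyl]-11-[chlorobis(cyclopentadienyl)zirconio]-8-[chlorobis(cyclopentadienyl)zirconiooxy]-3,5,7-trimethyldodeca-2,10-dienoate | C/C(=C\[C@@H](CO[Si](C)(C)C(C)(C)C)[C@@H](O[Zr](Cl)(C1C=CC=C1)C1C=CC=C1)[C@H](C)[C@H](O[Si](C)(C)C(C)(C)C)[C@H](C)C/C(C)=C/C(=O)OCC)[Zr](Cl)(C1C=CC=C1)C1C=CC=C1 | intermediate
21 | ethyl (2E,5R,6R,7S,8R,9S,10E)-6-(tert-butyldimethylsilyloxy)-9-[(tert-butyldimethylsilyloxy)methyl]-8-hydroxy-11-iodo-3,5,7-trimethyldodeca-2,10-dienoate | I/C(C)=C/[C@@H](CO[Si](C)(C)C(C)(C)C)[C@@H](O)[C@H](C)[C@H](O[Si](C)(C)C(C)(C)C)[C@H](C)C/C(C)=C/C(=O)OCC | intermediate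
22 | (2E,5R,6R,7S,8R,9S,10E)-6-(tert-butyldimethylsilyloxy)-9-[(tert-butyldimethylsilyloxy)methyl]-8-hydroxy-11-iodo-3,5,7-trimethyldodeca-2,10-dienoic acid | I/C(C)=C/[C@@H](CO[Si](C)(C)C(C)(C)C)[C@@H](O)[C@H](C)[C@H](O[Si](C)(C)C(C)(C)C)[C@H](C)C/C(C)=C/C(=O)O | intermediate
23 | 3-bromoprop-1-yne (propargyl bromide) | BrCC#C | starting material
24 | sodium (1Z)-1-[(4S)-4-benzyl-2-oxo-1,3-oxazolidin-3-yl]prop-1-en-1-olate | C/C=C(\[O-])N1[C@@H](Cc2ccccc2)COC1=O.[Na+] | intermediate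
25 | (4S)-4-benzyl-3-[(2R)-2-methylpent-4-ynoyl]-1,3-oxazolidin-2-one | O=C1OC[C@H](Cc2ccccc2)N1C(=O)[C@H](C)CC#C | intermediate
26 | (2R)-2-methylpent-4-yn-1-ol | OC[C@H](C)CC#C | intermediate
27 | (2R)-2-methylpent-4-ynal | O=C[C@H](C)CC#C | intermediate
28 | (4R,5Z)-6-iodo-4-methyloct-5-en-1-yne | CCC(=C/[C@H](C)CC#C)/I | intermediate
29 | (2E)-3-(tributylstannyl)prop-2-en-1-ol | CCCC[Sn](CCCC)(CCCC)/C=C/CO | starting material
30 | (2E)-3-(tributylstannyl)prop-2-enal | CCCC[Sn](CCCC)(CCCC)/C=C/C=O | intermediate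
31 | (1E,3S,4S)-4-methyl-1-(tributylstannyl)hexa-1,5-dien-3-yl diisopinocampheylborinate (Ipc from (+)-α-pinene) | CCCC[Sn](CCCC)(CCCC)/C=C/[C@@H](OB([C@@H]1C[C@@H]2C[C@H]([C@H]1C)C2(C)C)[C@@H]1C[C@@H]2C[C@H]([C@H]1C)C2(C)C)[C@@H](C)C=C | intermediate
32 | (1E,3S,4S)-4-methyl-1-(tributylstannyl)hexa-1,5-dien-3-ol | CCCC[Sn](CCCC)(CCCC)/C=C/[C@@H](O)[C@@H](C)C=C | intermediate
33 | (1E,3S,4S)-4-methyl-1-(tributylstannyl)hexa-1,5-dien-3-yl prop-2-enoate | CCCC[Sn](CCCC)(CCCC)/C=C/[C@@H](OC(=O)C=C)[C@@H](C)C=C | intermediate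
34 | (5S,6S)-5-methyl-6-[(E)-2-(tributylstannyl)ethenyl]-5,6-dihydro-2H-pyran-2-one | CCCC[Sn](CCCC)(CCCC)/C=C/[C@H]1OC(=O)C=C[C@@H]1C | intermediate
35 | (5S,6R)-6-[(1E,3Z,5R)-3-ethyl-5-methylocta-1,3-dien-7-yn-1-yl]-5-methyl-5,6-dihydro-2H-pyran-2-one | CCC(=C/[C@H](C)CC#C)/C=C/[C@H]1OC(=O)C=C[C@@H]1C | intermediate
36 | (5S,6R)-6-[(1E,3Z,5R,7E)-3-ethyl-5-methyl-8-(4,4,5,5-tetramethyl-1,3,2-dioxaborolan-2-yl)octa-1,3,7-trien-1-yl]-5-methyl-5,6-dihydro-2H-pyran-2-one | CCC(=C/[C@H](C)C/C=C/B1OC(C)(C)C(C)(C)O1)/C=C/[C@H]1OC(=O)C=C[C@@H]1C | intermediate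
37 | (2E,5R,6R,7S,8R,9S,10E,12E,15R,16Z,18E)-6-(tert-butyldimethylsilyloxy)-9-[(tert-butyldimethylsilyloxy)methyl]-17-ethyl-8-hydroxy-3,5,7,11,15-pentamethyl-19-[(2R,3S)-3-methyl-6-oxo-3,6-dihydro-2H-pyran-2-yl]nonadeca-2,10,12,16,18-pentaenoic acid | CCC(=C/[C@H](C)C/C=C/C(C)=C/[C@@H](CO[Si](C)(C)C(C)(C)C)[C@@H](O)[C@H](C)[C@H](O[Si](C)(C)C(C)(C)C)[C@H](C)C/C(C)=C/C(=O)O)/C=C/[C@H]1OC(=O)C=C[C@@H]1C | intermediate
38 | (2E,5R,6R,7R,9S,10E,12E,15R,16Z,18E)-6-(tert-butyldimethylsilyloxy)-9-[(tert-butyldimethylsilyloxy)methyl]-17-ethyl-3,5,7,11,15-pentamethyl-19-[(2R,3S)-3-methyl-6-oxo-3,6-dihydro-2H-pyran-2-yl]-8-oxononadeca-2,10,12,16,18-pentaenoic acid | CCC(=C/[C@H](C)C/C=C/C(C)=C/[C@@H](CO[Si](C)(C)C(C)(C)C)C(=O)[C@H](C)[C@H](O[Si](C)(C)C(C)(C)C)[C@H](C)C/C(C)=C/C(=O)O)/C=C/[C@H]1OC(=O)C=C[C@@H]1C | intermediate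
39 | (2E,5R,6R,7R,9S,10E,12E,15R,16Z,18E)-17-ethyl-6-hydroxy-9-(hydroxymethyl)-3,5,7,11,15-pentamethyl-19-[(2R,3S)-3-methyl-6-oxo-3,6-dihydro-2H-pyran-2-yl]-8-oxononadeca-2,10,12,16,18-pentaenoic acid | CCC(=C/[C@H](C)C/C=C/C(C)=C/[C@@H](CO)C(=O)[C@H](C)[C@H](O)[C@H](C)C/C(C)=C/C(=O)O)/C=C/[C@H]1OC(=O)C=C[C@@H]1C | target

## Step count and risks

Total step count: 24. Longest linear sequence: 13 steps (steps 1–5, 7–11, 22–24, from 1 and 2).

The three steps most likely to fail: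

Step 7 (syn-aldol of the 3-alkynoyl imide). The enolate of 14 may isomerise to the allenyl imide or react at its γ-carbon. The fallback leaves the alkyne donor; it sets out from 10 (with 11) and comes back to the route at 21. Commercial pent-3-yn-1-ol is hydrozirconated and iodinated (Cp2Zr(H)Cl, then I2) to (3E)-4-iodopent-3-en-1-ol F1. This is oxidised (TEMPO, PhI(OAc)2, then NaClO2) to (3E)-4-iodopent-3-enoic acid F2 and attached to 11 through its mixed pivalic anhydride to give (4R)-4-benzyl-3-[(3E)-4-iodopent-3-enoyl]-1,3-oxazolidin-2-one F3. This alkenyl imide has no allene pathway; its dibutylboron enolate adds to 10 to give the vinyl iodide syn-aldol adduct F4. LiBH4 then gives the iodo diol F5, and silylation of its primary hydroxyl (TBSCl, imidazole) gives 21 directly, so step 10 is no longer needed.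

Step 15 (α-iodo ylide olefination). Yield and Z/E ratio are often modest, and 27 is volatile and epimerisable. The fallback sets out from 27 and comes back at 35. CBr4 and PPh3 (first stage of the Corey–Fuchs sequence) give (3R)-1,1-dibromo-3-methylhex-1-en-5-yne F6. A trans-selective Negishi monoethylation (EtZnCl, Pd(DPEphos)Cl2) replaces only the bromine trans to the alkyl chain and gives (4R,5Z)-6-bromo-4-methyloct-5-en-1-yne F7. Stille coupling of F7 with 34 (Pd(t-Bu3P)2, CsF, NMP) gives 35.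

Step 22 (thallium-promoted Suzuki union). Protodeboronation, lactone opening or slow oxidative addition at the hindered iodide could defeat it. The fallback inverts the polarity and works without base; it sets out from 22 and 35 and comes back at 37. 22 is stannylated with (Bu3Sn)2 and Pd(PPh3)4 to the vinylstannane acid F8. 35 is hydrozirconated and iodinated (Cp2Zr(H)Cl, 1.1 equiv, 0 °C, then I2) to the (E)-vinyl iodide lactone F9. Stille coupling of F8 with F9 (Pd2(dba)3, AsPh3, NMP) gives 37.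

Further compounds

F1 | step 7 | (3E)-4-iodopent-3-en-1-ol | I/C(C)=C/CCO
F2 | step 7 | (3E)-4-iodopent-3-enoic acid | I/C(C)=C/CC(=O)O
F3 | step 7 | (4R)-4-benzyl-3-[(3E)-4-iodopent-3-enoyl]-1,3-oxazolidin-2-one | O=C1OC[C@@H](Cc2ccccc2)N1C(=O)C/C=C(C)/I
F4 | step 7 | ethyl (2E,5R,6R,7S,8S,9R,10E)-9-{[(4R)-4-benzyl-2-oxo-1,3-oxazolidin-3-yl]carbonyl}-6-(tert-butyldimethylsilyloxy)-8-hydroxy-11-iodo-3,5,7-trimethyldodeca-2,10-dienoate | O=C1OC[C@@H](Cc2ccccc2)N1C(=O)[C@H](/C=C(C)/I)[C@@H](O)[C@H](C)[C@H](O[Si](C)(C)C(C)(C)C)[C@H](C)C/C(C)=C/C(=O)OCC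
F5 | step 7 | ethyl (2E,5R,6R,7S,8R,9S,10E)-6-(tert-butyldimethylsilyloxy)-8-hydroxy-9-(hydroxymethyl)-11-iodo-3,5,7-trimethyldodeca-2,10-dienoate | OC[C@H](/C=C(C)/I)[C@@H](O)[C@H](C)[C@H](O[Si](C)(C)C(C)(C)C)[C@H](C)C/C(C)=C/C(=O)OCC
F6 | step 15 | (3R)-1,1-dibromo-3-methylhex-1-en-5-yne | BrC(Br)=C[C@H](C)CC#C
F7 | step 15 | (4R,5Z)-6-bromo-4-methyloct-5-en-1-yne | CCC(=C/[C@H](C)CC#C)/Br
F8 | step 22 | (2E,5R,6R,7S,8R,9S,10E)-6-(tert-butyldimethylsilyloxy)-9-[(tert-butyldimethylsilyloxy)methyl]-8-hydroxy-3,5,7-trimethyl-11-(tributylstannyl)dodeca-2,10-dienoic acid | CCCC[Sn](CCCC)(CCCC)/C(C)=C/[C@@H](CO[Si](C)(C)C(C)(C)C)[C@@H](O)[C@H](C)[C@H](O[Si](C)(C)C(C)(C)C)[C@H](C)C/C(C)=C/C(=O)O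
F9 | step 22 | (5S,6R)-6-[(1E,3Z,5R,7E)-3-ethyl-8-iodo-5-methylocta-1,3,7-trien-1-yl]-5-methyl-5,6-dihydro-2H-pyran-2-one | CCC(=C/[C@H](C)C/C=C/I)/C=C/[C@H]1OC(=O)C=C[C@@H]1C
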